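**Plan**

- Atom labels used below: bicyclo[3.3.1]nonane part C1 (isobutyryl), C2=O, C3 (spiro carbon), C4=O, C5 (geranyl), C6H2, C7H, C8Me2, C9=O; bridge C7–C10H2–C11H–C3; cyclopentane C3–C11–C12Me2–C13H(iPr)–C14H2.
- Retrosynthesis: the last operation cuts C7–C10 and C1–C8 together, back to a monocyclic spiro 2-acylcyclohexane-1,3,5-trione. Before that come the two allyl bonds at C5, then C1–C2 (Claisen onto a lactone carbonyl) and C4–C5 (acylation of a diketone dianion), then C12–C13 (radical 5-exo), C3–C4 and C3–C14 (lactone enolate chemistry), and C11–C12 (conjugate addition).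
- Forward: δ-lactone, then the cyclopentane (ring D) fused to it, then the trione ring B by opening the lactone, then in one operation the seven-membered ring C3–C4–C5–C6–C7–C10–C11 (ring C) and ring A (C1–C9–C5–C6–C7–C8).
- Stereochemistry: C11 from the rhodium/BINAP conjugate addition; C3 and C13 relayed from C11 (anti attack on the lactone enolate, cis ring fusion, chair-like 5-exo transition state); C5 by alkylation anti to the C11 side arm; C7 and C1 fixed by the cage in the key step.
- Feature that makes the key event possible: ring B carries on one face, at its 1,3,5-related carbons, the C10 methylene (on C11 next to spiro C3), the prenyl unit C6–C7=C8 on C5, and the nucleophilic enol carbon C1 of the 2-acyl-1,3-dione. A C10 radical can therefore add to C7, and the C8 cation that follows is captured by C1.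

Key step: step 11

Remark: (S)-BINAP is assumed to give the 4S lactone 3, the sense expected for this catalyst with cyclic enones and unsaturated lactones; if the sense proves opposite, (R)-BINAP is used.

**Step 1**
Reactants: 1 5,6-dihydro-2H-pyran-2-one; 2 potassium isopropenyltrifluoroborate
Product: 3 (S)-4-isopropenyl-tetrahydropyran-2-one
Conditions: [Rh(cod)2]BF4 (3 mol%), (S)-BINAP (3.3 mol%), toluene–H2O (10:1), 100 °C
Reagents that add atoms: none
Why: Rhodium-catalysed asymmetric 1,4-addition of an alkenylboron reagent to an unsaturated lactone (Hayashi–Miyaura reaction), in which the chiral bisphosphine selects the face of C11 and water protonates the rhodium enolate.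

**Step 2**
Reactants: 3 (S)-4-isopropenyl-tetrahydropyran-2-one; 4 prenyl bromide
Product: 5 (3R,4S)-3-prenyl-4-isopropenyl-tetrahydropyran-2-one (trans)
Conditions: LiN(iPr)2 (1.1 equiv), THF, −78 °C; then 4, DMPU, −78 → −40 °C
Reagents that add atoms: none
Why: Alkylation of a δ-lactone enolate, which should enter trans to the C11 substituent; the C3 centre made here is planarised again in step 3.

**Step 3**
Reactants: 5 (3R,4S)-3-prenyl-4-isopropenyl-tetrahydropyran-2-one
Product: 6 (3S,4R)-2-oxo-3-prenyl-4-isopropenyl-tetrahydropyran-3-carboxylic acid (prenyl cis to isopropenyl)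
Conditions: LiN(iPr)2 (1.2 equiv), THF, −78 °C; CO2 gas, −78 → 0 °C; 1 M HCl, 0 °C
Reagents that add atoms: carbon dioxide, O=C=O
Why: C-carboxylation of the trisubstituted lactone enolate, with CO2 approaching anti to the C11 isopropenyl group, so that quaternary C3 is set with prenyl and isopropenyl cis as ring D requires.

**Step 4**
Reactants: 6 (3S,4R)-2-oxo-3-prenyl-4-isopropenyl-tetrahydropyran-3-carboxylic acid
Product: 7 cis-fused cyclopentane–δ-lactone acid (C3 carboxylic acid; C13 isopropyl trans to C10)
Conditions: Mn(dpm)3 (10 mol%), PhSiH3 (2 equiv), tBuOOH (1.5 equiv), iPrOH, 25 °C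
Reagents that add atoms: none
Why: Mukaiyama-type metal-hydride hydrogen atom transfer to the 1,1-disubstituted alkene gives the tertiary C12 radical, which cyclises 5-exo-trig onto the prenyl CH and is then reduced by a second hydrogen atom transfer; the ring fusion must be cis, and C13 is set by the chair-like transition state with the C11–C10 bond pseudo-equatorial, placing isopropyl trans to C10.

**Step 5**
Reactants: 7 cis-fused cyclopentane–δ-lactone acid; 8 5-methylhexane-2,4-dione
Product: 10 lactone triketone (6-methyl-3,5-dioxoheptanoyl group on C3), via acid chloride 9 (not isolated)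
Conditions: (COCl)2, DMF (cat.), CH2Cl2, 0 → 25 °C, evaporate; 8 (2.5 equiv), LiN(iPr)2 (5.1 equiv), THF, −78 → 0 °C, then 9, −78 °C; AcOH
Reagents that add atoms: oxalyl chloride, ClC(=O)C(=O)Cl (supplies the chlorine of 9)
Why: C-acylation of a β-diketone dianion at its terminal methyl carbon (forming C4–C5); the acid chloride reacts far faster than the lactone, so the free carboxyl carbon becomes C4 and the lactone carbonyl is kept for C2.

**Step 6**
Reactants: 10 lactone triketone
Product: 12 silyl ether of the spiro trione (ring B closed; C5 unsubstituted; CH2CH2OTBS arm on C11), via disodium alkoxide enolate 11 (not isolated)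
Conditions: NaH (3 equiv), THF, 0 → 65 °C; then tBuMe2SiCl (2.2 equiv), 0 °C; 1 M HCl, 0 °C
Reagents that add atoms: tert-butyldimethylsilyl chloride, CC(C)(C)[Si](C)(C)Cl
Why: Intramolecular Claisen (Dieckmann-type) condensation of the doubly activated C1 carbanion onto the lactone carbonyl closes ring B, driven by formation of the triketone enolate; because the lactone is cis-fused, C2 ends cis to C10 and C4 trans, which fixes the sense of spiro C3 needed later.

**Step 7**
Reactants: 12 silyl ether of the spiro trione; 4 prenyl bromide
Product: 13 C5-prenyl spiro trione silyl ether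
Conditions: LiN(SiMe3)2 (2.1 equiv), THF, −78 °C; 4 (1.05 equiv), −78 → −20 °C; 1 M HCl
Reagents that add atoms: none
Why: C-alkylation of the dianion of a 2-acylcyclohexane-1,3,5-trione at its most basic carbon C5, as in the dearomatising allylation of acylphloroglucinols; no lasting stereocentre is formed because C5 still enolises.

**Step 8**
Reactants: 13 C5-prenyl spiro trione silyl ether; 14 geranyl bromide
Product: 15 C5-geranyl C5-prenyl spiro trione silyl ether (prenyl cis to C11)
Conditions: LiN(SiMe3)2 (2.1 equiv), THF, −78 °C; 14 (1.1 equiv), −78 → −20 °C; 1 M HCl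
Reagents that add atoms: none
Why: Second C-alkylation of the same dianion; the silyloxyethyl arm on C11 lies over one face of ring B, so geranyl bromide should enter from the face of C14H2 and leave the prenyl group cis to C11, which sets quaternary C5.

**Step 9**
Reactants: 15 C5-geranyl C5-prenyl spiro trione silyl ether
Product: 17 carboxymethyl spiro trione (CH2CO2H on C11), via primary alcohol 16 (not isolated)
Conditions: HF·pyridine, pyridine, THF, 0 °C; then nPr4N[RuO4] (10 mol%), N-methylmorpholine N-oxide monohydrate (10 equiv), MeCN, 25 °C
Reagents that add atoms: water (from N-methylmorpholine N-oxide monohydrate), O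
Why: Desilylation followed by Ley–Griffith oxidation in the presence of water, which takes the primary alcohol through the aldehyde hydrate to the acid under neutral conditions that spare the trisubstituted alkenes; C5 is already quaternary, so the transient aldehyde has no enolisable neighbour to condense with.

**Step 10**
Reactants: 17 carboxymethyl spiro trione; 18 N-hydroxyphthalimide
Product: 19 N-acyloxyphthalimide of 17
Conditions: 18 (1.5 equiv), iPrN=C=NiPr (1.2 equiv), DMAP (5 mol%), CH2Cl2, 0 → 25 °C
Reagents that add atoms: none
Why: Carbodiimide (Steglich-type) esterification to the redox-active ester; the excess of the N-hydroxy nucleophile should outrun acylation of the hydrogen-bonded enol.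

**Step 11**
Reactants: 19 N-acyloxyphthalimide of 17
Product: 22 CNP0379246.1 (target; C1 S, C3 S, C5 R, C7 R, C11 R, C13 R in the labels above), via primary alkyl radical 20 (not isolated), via tertiary cation 21 (not isolated)
Conditions: fac-Ir(ppy)3 (2 mol%), (CF3)2CHOH–CH2Cl2 (1:1), 0.01 M, 450 nm LEDs, argon, 25 °C
Reagents that add atoms: none
Why: Proposed new method: the excited iridium complex transfers an electron to the N-acyloxyphthalimide, which loses phthalimide anion and CO2 to give the primary C10 radical 20; this radical, held over the face of ring B that carries only the C5 prenyl group, adds 7-exo-trig to the CH terminus C7, the tertiary C8 radical is oxidised by the tetravalent iridium formed in the first electron transfer to cation 21, and the enol carbon C1 captures C8 with loss of a proton to phthalimide anion, so that ring C (radical 7-exo-trig) and ring A (cationic C-alkylation of the enol through a six-membered chair) close in one redox-neutral operation. The closest known reaction types are the photoredox decarboxylative radical–polar crossover carbofunctionalisation of alkenes with N-acyloxyphthalimides and the acid-mediated cationic cyclisation in which a prenyl-derived tertiary cation alkylates C1 of a 2-acylcyclohexane-1,3-dione enol to close the bicyclo[3.3.1]nonane core, which is also the presumed biosynthetic ring closure. C7 need not be set in the radical addition, which should favour the epimer with C8 turned away from ring B (allylic strain), because cation 21 can epimerise at C7 in the non-nucleophilic solvent by reversible 1,2-hydride shift between C7 and C8, and only the epimer with C8 on the concave face can reach C1; C1 is fixed by the cage, since the bond can form only on the face of ring B that carries the bridge. The step needs the radical to choose C7 over the geranyl alkenes, the C1 enol carbon and the allylic C6–H, and needs C- rather than O-alkylation: the geranyl group lies on the opposite face, C5 is quaternary, C1 is fully substituted and polarity-mismatched for a nucleophilic alkyl radical, hexafluoroisopropanol hydrogen-bonds the enol oxygens, and only C-attack gives the strain-free homoadamantane.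

**Compound list**

1 | 5,6-dihydro-2H-pyran-2-one | O=C1C=CCCO1 | starting material
2 | potassium trifluoro(prop-1-en-2-yl)borate | [K+].CC(=C)[B-](F)(F)F | starting material
3 | (S)-4-(prop-1-en-2-yl)tetrahydro-2H-pyran-2-one | CC(=C)[C@H]1CCOC(=O)C1 | intermediate
4 | prenyl bromide (1-bromo-3-methylbut-2-ene) | CC(C)=CCBr | starting material
5 | (3R,4S)-3-(3-methylbut-2-en-1-yl)-4-(prop-1-en-2-yl)tetrahydro-2H-pyran-2-one, trans | CC(=C)[C@H]1CCOC(=O)[C@@H]1CC=C(C)C | intermediate
6 | (3S,4R)-3-(3-methylbut-2-en-1-yl)-2-oxo-4-(prop-1-en-2-yl)tetrahydro-2H-pyran-3-carboxylic acid, prenyl cis to isopropenyl | CC(=C)[C@H]1CCOC(=O)[C@]1(CC=C(C)C)C(=O)O | intermediate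
7 | cis-fused 6-isopropyl-5,5-dimethyl-1-oxohexahydrocyclopenta[c]pyran-7a(1H)-carboxylic acid, isopropyl trans to the ring CH2 on C11 | OC(=O)[C@]12C[C@H](C(C)C)C(C)(C)[C@H]1CCOC2=O | intermediate
8 | 5-methylhexane-2,4-dione | CC(C)C(=O)CC(=O)C | starting material
9 | acid chloride of 7 | ClC(=O)[C@]12C[C@H](C(C)C)C(C)(C)[C@H]1CCOC2=O | intermediate
10 | lactone triketone: 7a-(6-methyl-3,5-dioxoheptanoyl) analogue of 7 | CC(C)C(=O)CC(=O)CC(=O)[C@]12C[C@H](C(C)C)C(C)(C)[C@H]1CCOC2=O | intermediate
11 | disodium alkoxide enolate of the ring-B-closed hydroxyethyl spiro trione | [Na+].[Na+].CC(C)C(=O)C1=C([O-])CC(=O)[C@]2(C1=O)C[C@H](C(C)C)C(C)(C)[C@H]2CC[O-] | intermediate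
12 | 2-isobutyryl spiro[4.5] trione (enol form) with CH2CH2OTBS on C11, gem-dimethyl on C12, isopropyl on C13, C5 unsubstituted | CC(C)C(=O)C1=C(O)CC(=O)[C@]2(C1=O)C[C@H](C(C)C)C(C)(C)[C@H]2CCO[Si](C)(C)C(C)(C)C | intermediate
13 | C5-prenyl derivative of 12 (dienol form) | CC(C)C(=O)C1=C(O)C(CC=C(C)C)=C(O)[C@]2(C1=O)C[C@H](C(C)C)C(C)(C)[C@H]2CCO[Si](C)(C)C(C)(C)C | intermediate
14 | geranyl bromide ((E)-1-bromo-3,7-dimethylocta-2,6-diene) | CC(C)=CCC/C(C)=C/CBr | starting material
15 | C5-geranyl C5-prenyl derivative of 12, prenyl cis to C11 | CC(C)C(=O)C1=C(O)[C@@](CC=C(C)C)(C/C=C(C)/CCC=C(C)C)C(=O)[C@]2(C1=O)C[C@H](C(C)C)C(C)(C)[C@H]2CCO[Si](C)(C)C(C)(C)C | intermediate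
16 | primary alcohol from 15 (CH2CH2OH on C11) | CC(C)C(=O)C1=C(O)[C@@](CC=C(C)C)(C/C=C(C)/CCC=C(C)C)C(=O)[C@]2(C1=O)C[C@H](C(C)C)C(C)(C)[C@H]2CCO | intermediate
17 | carboxylic acid (CH2CO2H on C11) | CC(C)C(=O)C1=C(O)[C@@](CC=C(C)C)(C/C=C(C)/CCC=C(C)C)C(=O)[C@]2(C1=O)C[C@H](C(C)C)C(C)(C)[C@H]2CC(=O)O | intermediate
18 | N-hydroxyphthalimide | ON1C(=O)c2ccccc2C1=O | starting material
19 | N-acyloxyphthalimide of 17 | CC(C)C(=O)C1=C(O)[C@@](CC=C(C)C)(C/C=C(C)/CCC=C(C)C)C(=O)[C@]2(C1=O)C[C@H](C(C)C)C(C)(C)[C@H]2CC(=O)ON3C(=O)c4ccccc4C3=O | intermediate
20 | primary C10 radical | CC(C)C(=O)C1=C(O)[C@@](CC=C(C)C)(C/C=C(C)/CCC=C(C)C)C(=O)[C@]2(C1=O)C[C@H](C(C)C)C(C)(C)[C@H]2[CH2] | intermediate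
21 | ring-C-closed tertiary C8 cation (productive C7 epimer shown) | CC(C)=CCC/C(C)=C/C[C@@]12C[C@H]([C+](C)C)C[C@@H]3C(C)(C)[C@@H](C(C)C)C[C@]3(C1=O)C(=O)C(C(=O)C(C)C)=C2O | intermediate
22 | CNP0379246.1 | CC(C)=CCC/C(C)=C/C[C@@]12C[C@H]3C[C@@H]4C(C)(C)[C@@H](C(C)C)C[C@]4(C1=O)C(=O)[C@@](C(=O)C(C)C)(C2=O)C3(C)C | target

**Total step count:** 11. **Longest linear sequence:** 11 steps (from 1).

**Steps most likely to fail**

1. Step 11 (proposed new method). The C10 radical may be lost by intramolecular hydrogen transfer from the allylic C6–H or by 5-exo addition to C1 before it reaches C7. The C8 cation may also lose a proton, or be captured at oxygen or through the ring cation at C7, instead of alkylating C1. Fallback, from 19: a photoinduced palladium-catalysed decarboxylative Heck-type cyclisation (Pd(PPh3)2Cl2, Xantphos, N,N-dimethylacetamide, blue LEDs) should form the same C7–C10 bond and end by β-hydride elimination, giving the ring-C-closed 7-isopropenyl trione (both C7 epimers) F1. Formic acid at 25 °C should then protonate the 1,1-disubstituted alkene to the C8 cation, which equilibrates at C7 by hydride shift and alkylates C1 (the known acid-mediated cationic cyclisation of prenylated acylphloroglucinol-type enols), returning to the route at 22.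

2. Step 8. Facial selectivity in the second C5 alkylation may be poor, and O-alkylation may compete. Fallback, from 13: replace substrate control by catalyst control in a palladium-catalysed Tsuji–Trost allylic alkylation with geranyl methyl carbonate (Pd2(dba)3, (R,R)- or (S,S)-DACH-phenyl bisphosphine ligand, THF, 25 °C, no added base), with the ligand enantiomer chosen to place geranyl anti to C11; this returns directly to 15 and no new compound is formed (F0).

3. Step 4. Hydrogen atom transfer to the prenyl alkene may compete with transfer to the isopropenyl group, the tertiary radical may be reduced before ring closure, and selectivity at C13 may be modest. Fallback, from 6: thiyl-radical-mediated diene cyclisation (PhSH, AIBN, benzene, 80 °C). The thiyl radical adds reversibly to the terminal CH2 of the isopropenyl group, the tertiary C12 radical closes 5-exo onto the prenyl group and takes hydrogen from the thiol, giving the phenylthiomethyl bicyclic lactone acid F2. Desulfurisation with Raney Ni in ethanol turns CH2SPh into the second C12 methyl and returns to the route at 7.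

**Further compounds**

F1 | step 11 | ring-C-closed 7-isopropenyl spiro trione (C7 epimers) | CC(C)=CCC/C(C)=C/C[C@@]12CC(C(C)=C)C[C@@H]3C(C)(C)[C@@H](C(C)C)C[C@]3(C1=O)C(=O)C(C(=O)C(C)C)=C2O
F0 | step 8 | none | none
F2 | step 4 | phenylthiomethyl bicyclic lactone acid (C12 epimers) | OC(=O)[C@]12C[C@H](C(C)C)C(C)(CSc3ccccc3)[C@H]1CCOC2=O
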